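**Assumption:** 2,4-dihydroxyphenylacetic acid (1) is taken as an inexpensive catalogue compound; the target is the trans (2S,3S) isomer, as the SMILES encodes (MOM = methoxymethyl).

## Retrosynthetic overview

1. Target 18 ⇒ C2–O1 bond: acid-triggered MOM removal and cyclodehydration of the (1S,2S)-benzylic alcohol 16; the C3 centre steers the aryl group trans.
2. 16 ⇒ C3 methyl from the CH2OH of 1,3-diol 14 (primary tosylate 15, then hydride); 14 ⇒ reductive removal of the oxazolidinone from aldol adduct 13.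
3. 13 ⇒ key C2–C3 bond: Evans syn-aldol between the boron enolate of N-(arylacetyl)oxazolidinone 9 (ring A fragment) and 3,4,5-trimethoxybenzaldehyde 10 (ring C fragment); both stereocentres are set here.
4. 9 ⇒ arylacetic acid 6 plus auxiliary 7; 6 ⇒ acid 1 by esterification, bis-MOM protection, C5 bromination, Stille allylation and saponification.
5. Ring order: rings A and C are bought as benzene rings; the dihydrofuran ring (ring B) is the only ring formed, in the last step.

## Route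

Step 1
Reactants: 1 2,4-dihydroxyphenylacetic acid
Product: 2 methyl 2-(2,4-dihydroxyphenyl)acetate
Conditions: MeOH, H2SO4 (cat.), reflux
Reagents that add atoms: methanol, CO
Why: Fischer esterification in excess methanol gives the open methyl ester rather than the lactone, masking the acid for the ring chemistry that follows.

Step 2
Reactants: 2 methyl 2-(2,4-dihydroxyphenyl)acetate
Product: 3 methyl 2-[2,4-bis(methoxymethoxy)phenyl]acetate
Conditions: MOMCl, i-Pr2NEt, CH2Cl2, 0 °C → rt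
Reagents that add atoms: chloromethyl methyl ether, COCCl
Why: O-alkylation of both phenols (MOM acetal protection) gives ethers that survive base, hydride, palladium and boron enolate chemistry and fall off with acid at the end.

Step 3
Reactants: 3 methyl 2-[2,4-bis(methoxymethoxy)phenyl]acetate
Product: 4 methyl 2-[5-bromo-2,4-bis(methoxymethoxy)phenyl]acetate
Conditions: NBS, MeCN, 0 °C → rt, dark
Reagents that add atoms: N-bromosuccinimide, O=C1CCC(=O)N1Br
Why: Electrophilic aromatic bromination goes to C5, which is para to one OMOM and ortho to the other, while the equally activated C3 is blocked between the two OMOM groups.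

Step 4
Reactants: 4 methyl 2-[5-bromo-2,4-bis(methoxymethoxy)phenyl]acetate
Product: 5 methyl 2-[5-allyl-2,4-bis(methoxymethoxy)phenyl]acetate
Conditions: allylSnBu3, Pd(PPh3)4 (5 mol %), DMF, 95 °C
Reagents that add atoms: allyltributylstannane, C=CC[Sn](CCCC)(CCCC)CCCC
Why: Stille cross-coupling on zerovalent palladium (oxidative addition, allyl transfer from tin, reductive elimination) installs the allyl group on a simple achiral ester where the regiochemistry is already fixed by the bromide.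

Step 5
Reactants: 5 methyl 2-[5-allyl-2,4-bis(methoxymethoxy)phenyl]acetate
Product: 6 2-[5-allyl-2,4-bis(methoxymethoxy)phenyl]acetic acid
Conditions: LiOH·H2O, THF/MeOH/H2O, rt; then 1 M HCl to pH 3–4 at 0 °C
Reagents that add atoms: lithium hydroxide, [Li+].[OH-]
Why: Ester saponification is mild enough to leave the allyl group unisomerised, and brief cold acidification spares the MOM ethers.

Step 6
Reactants: 6 2-[5-allyl-2,4-bis(methoxymethoxy)phenyl]acetic acid; 7 (S)-4-benzyl-2-oxazolidinone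
Product: 9 (S)-4-benzyl-3-{2-[5-allyl-2,4-bis(methoxymethoxy)phenyl]acetyl}oxazolidin-2-one, via mixed pivalic anhydride 8 (not isolated)
Conditions: PivCl, Et3N, THF, −20 °C; then 7, LiCl, −20 °C → rt
Reagents that add atoms: none
Why: N-acylation through the mixed pivalic anhydride (LiCl/Et3N activation of the oxazolidinone, attack at the less hindered arylacetyl carbonyl) avoids an acid chloride, ketene formation and strong base.

Step 7
Reactants: 9 (S)-4-benzyl-3-{2-[5-allyl-2,4-bis(methoxymethoxy)phenyl]acetyl}oxazolidin-2-one; 10 3,4,5-trimethoxybenzaldehyde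
Product: 13 (S)-4-benzyl-3-[(2S,3S)-2-[5-allyl-2,4-bis(methoxymethoxy)phenyl]-3-hydroxy-3-(3,4,5-trimethoxyphenyl)propanoyl]oxazolidin-2-one, via Z-dibutylboron enolate 11 (not isolated), via dibutylboron aldolate 12 (not isolated)
Conditions: Bu2BOTf, i-Pr2NEt, CH2Cl2, −78 → 0 °C; 10, −78 → 0 °C; then pH 7 buffer, MeOH, 30% H2O2, 0 °C
Reagents that add atoms: none
Why: Evans syn-aldol: the Z-boron enolate reacts through a closed Zimmerman–Traxler chair on the face away from the benzyl group of the dipole-minimised auxiliary, forming the C2–C3 bond between the ring A and ring C fragments and setting both centres as (2S,3S).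

Step 8
Reactants: 13 (S)-4-benzyl-3-[(2S,3S)-2-[5-allyl-2,4-bis(methoxymethoxy)phenyl]-3-hydroxy-3-(3,4,5-trimethoxyphenyl)propanoyl]oxazolidin-2-one
Product: 14 (1S,2R)-2-[5-allyl-2,4-bis(methoxymethoxy)phenyl]-1-(3,4,5-trimethoxyphenyl)propane-1,3-diol
Conditions: LiBH4, MeOH (2 equiv), THF, 0 °C
Reagents that add atoms: none
Why: Reductive cleavage of the imide (hydride attack at the exocyclic acyl carbonyl, assisted by the neighbouring alkoxide) gives the 1,3-diol cold enough to suppress retro-aldol, and neither stereocentre is touched (the R descriptor reflects changed CIP priorities only).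

Step 9
Reactants: 14 (1S,2R)-2-[5-allyl-2,4-bis(methoxymethoxy)phenyl]-1-(3,4,5-trimethoxyphenyl)propane-1,3-diol
Product: 15 (2R,3S)-2-[5-allyl-2,4-bis(methoxymethoxy)phenyl]-3-hydroxy-3-(3,4,5-trimethoxyphenyl)propyl 4-methylbenzenesulfonate
Conditions: TsCl (1.1 equiv), pyridine, CH2Cl2, 0 °C
Reagents that add atoms: 4-methylbenzenesulfonyl chloride, Cc1ccc(cc1)S(=O)(=O)Cl
Why: Selective sulfonylation: the unhindered primary hydroxyl reacts far faster than the congested secondary benzylic one.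

Step 10
Reactants: 15 (2R,3S)-2-[5-allyl-2,4-bis(methoxymethoxy)phenyl]-3-hydroxy-3-(3,4,5-trimethoxyphenyl)propyl 4-methylbenzenesulfonate
Product: 16 (1S,2S)-2-[5-allyl-2,4-bis(methoxymethoxy)phenyl]-1-(3,4,5-trimethoxyphenyl)propan-1-ol
Conditions: LiEt3BH, THF, 0 °C → rt
Reagents that add atoms: none
Why: SN2 hydride displacement of the primary tosylate turns CH2OTs into the C3 methyl group without touching either stereocentre (the descriptor becomes S only through changed priorities).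

Step 11
Reactants: 16 (1S,2S)-2-[5-allyl-2,4-bis(methoxymethoxy)phenyl]-1-(3,4,5-trimethoxyphenyl)propan-1-ol
Product: 18 (2S,3S)-5-allyl-3-methyl-2-(3,4,5-trimethoxyphenyl)-2,3-dihydrobenzofuran-6-ol, via MOM-free triol 17 (not isolated)
Conditions: 3 M aq HCl, MeOH, 50 °C, dilute (0.02 M)
Reagents that add atoms: none
Why: Acid-catalysed acetal cleavage followed by cyclodehydration: the trimethoxyphenyl-stabilised benzylic cation is captured 5-exo by the ortho phenol with the aryl group trans to the C3 methyl (kinetically and thermodynamically preferred), so the aldol-derived C3 centre fixes C2 as S.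

## Compound list

1 | 2,4-dihydroxyphenylacetic acid | OC(=O)Cc1ccc(O)cc1O | starting material
2 | methyl 2-(2,4-dihydroxyphenyl)acetate | COC(=O)Cc1ccc(O)cc1O | intermediate
3 | methyl 2-[2,4-bis(methoxymethoxy)phenyl]acetate | COC(=O)Cc1ccc(OCOC)cc1OCOC | intermediate
4 | methyl 2-[5-bromo-2,4-bis(methoxymethoxy)phenyl]acetate | COC(=O)Cc1cc(Br)c(OCOC)cc1OCOC | intermediate
5 | methyl 2-[5-allyl-2,4-bis(methoxymethoxy)phenyl]acetate | COC(=O)Cc1cc(CC=C)c(OCOC)cc1OCOC | intermediate
6 | 2-[5-allyl-2,4-bis(methoxymethoxy)phenyl]acetic acid | OC(=O)Cc1cc(CC=C)c(OCOC)cc1OCOC | intermediate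
7 | (S)-4-benzyl-2-oxazolidinone | O=C1N[C@@H](Cc2ccccc2)CO1 | starting material
8 | 2-[5-allyl-2,4-bis(methoxymethoxy)phenyl]acetic pivalic anhydride | CC(C)(C)C(=O)OC(=O)Cc1cc(CC=C)c(OCOC)cc1OCOC | intermediate
9 | (S)-4-benzyl-3-{2-[5-allyl-2,4-bis(methoxymethoxy)phenyl]acetyl}oxazolidin-2-one | O=C1OC[C@H](Cc2ccccc2)N1C(=O)Cc1cc(CC=C)c(OCOC)cc1OCOC | intermediate
10 | 3,4,5-trimethoxybenzaldehyde | COc1cc(C=O)cc(OC)c1OC | starting material
11 | (S)-4-benzyl-3-[(Z)-2-[5-allyl-2,4-bis(methoxymethoxy)phenyl]-1-(dibutylboryloxy)vinyl]oxazolidin-2-one | CCCCB(CCCC)O/C(=C\c1cc(CC=C)c(OCOC)cc1OCOC)N1[C@@H](Cc2ccccc2)COC1=O | intermediate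
12 | (S)-4-benzyl-3-[(2S,3S)-2-[5-allyl-2,4-bis(methoxymethoxy)phenyl]-3-(dibutylboryloxy)-3-(3,4,5-trimethoxyphenyl)propanoyl]oxazolidin-2-one | O=C1OC[C@H](Cc2ccccc2)N1C(=O)[C@@H](c1cc(CC=C)c(OCOC)cc1OCOC)[C@H](OB(CCCC)CCCC)c1cc(OC)c(OC)c(OC)c1 | intermediate
13 | (S)-4-benzyl-3-[(2S,3S)-2-[5-allyl-2,4-bis(methoxymethoxy)phenyl]-3-hydroxy-3-(3,4,5-trimethoxyphenyl)propanoyl]oxazolidin-2-one | O=C1OC[C@H](Cc2ccccc2)N1C(=O)[C@@H](c1cc(CC=C)c(OCOC)cc1OCOC)[C@H](O)c1cc(OC)c(OC)c(OC)c1 | intermediate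
14 | (1S,2R)-2-[5-allyl-2,4-bis(methoxymethoxy)phenyl]-1-(3,4,5-trimethoxyphenyl)propane-1,3-diol | OC[C@@H](c1cc(CC=C)c(OCOC)cc1OCOC)[C@H](O)c1cc(OC)c(OC)c(OC)c1 | intermediate
15 | (2R,3S)-2-[5-allyl-2,4-bis(methoxymethoxy)phenyl]-3-hydroxy-3-(3,4,5-trimethoxyphenyl)propyl 4-methylbenzenesulfonate | Cc1ccc(cc1)S(=O)(=O)OC[C@@H](c1cc(CC=C)c(OCOC)cc1OCOC)[C@H](O)c1cc(OC)c(OC)c(OC)c1 | intermediate
16 | (1S,2S)-2-[5-allyl-2,4-bis(methoxymethoxy)phenyl]-1-(3,4,5-trimethoxyphenyl)propan-1-ol | C[C@@H](c1cc(CC=C)c(OCOC)cc1OCOC)[C@H](O)c1cc(OC)c(OC)c(OC)c1 | intermediate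
17 | 4-allyl-6-[(1S,2S)-1-hydroxy-1-(3,4,5-trimethoxyphenyl)propan-2-yl]benzene-1,3-diol | C[C@@H](c1cc(CC=C)c(O)cc1O)[C@H](O)c1cc(OC)c(OC)c(OC)c1 | intermediate
18 | (2S,3S)-5-allyl-3-methyl-2-(3,4,5-trimethoxyphenyl)-2,3-dihydrobenzofuran-6-ol | C=CCc1cc2c(cc1O)O[C@H](c1cc(OC)c(OC)c(OC)c1)[C@H]2C | target

## Step count and risks

Total steps: 11. Longest linear sequence: 11 steps (1 → 18); auxiliary 7 and aldehyde 10 are used as bought.

**Step 7 (aldol).** The ortho-substituted arylacetyl imide is hindered, Bu2BOTf could attack the ortho-OMOM group, and the α-aryl aldol adduct is prone to retro-aldol on work-up. The fallback sets out from acid 6 and comes back at diol 14. Acid 6 is coupled with (S)-4-benzylthiazolidine-2-thione (DCC, DMAP, CH2Cl2) to give 2-[5-allyl-2,4-bis(methoxymethoxy)phenyl]-1-[(S)-4-benzyl-2-thioxothiazolidin-3-yl]ethan-1-one F1. Its chlorotitanium enolate (TiCl4, i-Pr2NEt, N-methyl-2-pyrrolidinone, CH2Cl2, −78 °C) adds to aldehyde 10 in a Crimmins-type aldol with the same facial sense, giving (2S,3S)-2-[5-allyl-2,4-bis(methoxymethoxy)phenyl]-1-[(S)-4-benzyl-2-thioxothiazolidin-3-yl]-3-hydroxy-3-(3,4,5-trimethoxyphenyl)propan-1-one F2. The labile thioimide is cleaved directly with NaBH4 (THF/EtOH, 0 °C) to diol 14.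

**Step 10 (hydride displacement).** The alkoxide formed from the free hydroxyl, or the electron-rich ortho-alkoxyaryl group, can displace the tosylate internally (oxetane or ring-closed by-products) before hydride arrives. The fallback sets out from diol 14 and comes back at alcohol 16, bypassing the tosylate. Selective iodination of the primary hydroxyl (I2, PPh3, imidazole, CH2Cl2, 0 °C) gives (1S,2S)-2-[5-allyl-2,4-bis(methoxymethoxy)phenyl]-3-iodo-1-(3,4,5-trimethoxyphenyl)propan-1-ol F3. Radical deiodination (Bu3SnH, AIBN cat., toluene, 80 °C) then gives 16 with no alkoxide or ionising conditions.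

**Step 11 (cationic ring closure).** Capture of the benzylic cation may give some cis isomer, and a hydride shift or elimination from the cation would erode the C3 centre. The fallback sets out from 16 and comes back at target 18, closing the ring by SN2 instead.
- Mitsunobu esterification (PPh3, DIAD, 4-nitrobenzoic acid, THF, 0 °C) inverts the carbinol to (1R,2S)-2-[5-allyl-2,4-bis(methoxymethoxy)phenyl]-1-(3,4,5-trimethoxyphenyl)propyl 4-nitrobenzoate F4.
- K2CO3/MeOH releases (1R,2S)-2-[5-allyl-2,4-bis(methoxymethoxy)phenyl]-1-(3,4,5-trimethoxyphenyl)propan-1-ol F5.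
- The MOM ethers are removed without Brønsted acid (TMSOTf, 2,2'-bipyridyl, CH2Cl2, 0 °C, then H2O) to give 4-allyl-6-[(1R,2S)-1-hydroxy-1-(3,4,5-trimethoxyphenyl)propan-2-yl]benzene-1,3-diol F6.
- Intramolecular Mitsunobu etherification (PPh3, DIAD, THF, 0 °C, high dilution) closes the ring with inversion at C2 and gives 18 directly.

## Further compounds

F1 | step 7 | 2-[5-allyl-2,4-bis(methoxymethoxy)phenyl]-1-[(S)-4-benzyl-2-thioxothiazolidin-3-yl]ethan-1-one | S=C1SC[C@H](Cc2ccccc2)N1C(=O)Cc1cc(CC=C)c(OCOC)cc1OCOC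
F2 | step 7 | (2S,3S)-2-[5-allyl-2,4-bis(methoxymethoxy)phenyl]-1-[(S)-4-benzyl-2-thioxothiazolidin-3-yl]-3-hydroxy-3-(3,4,5-trimethoxyphenyl)propan-1-one | S=C1SC[C@H](Cc2ccccc2)N1C(=O)[C@@H](c1cc(CC=C)c(OCOC)cc1OCOC)[C@H](O)c1cc(OC)c(OC)c(OC)c1
F3 | step 10 | (1S,2S)-2-[5-allyl-2,4-bis(methoxymethoxy)phenyl]-3-iodo-1-(3,4,5-trimethoxyphenyl)propan-1-ol | IC[C@@H](c1cc(CC=C)c(OCOC)cc1OCOC)[C@H](O)c1cc(OC)c(OC)c(OC)c1
F4 | step 11 | (1R,2S)-2-[5-allyl-2,4-bis(methoxymethoxy)phenyl]-1-(3,4,5-trimethoxyphenyl)propyl 4-nitrobenzoate | C[C@@H](c1cc(CC=C)c(OCOC)cc1OCOC)[C@@H](OC(=O)c1ccc(cc1)[N+](=O)[O-])c1cc(OC)c(OC)c(OC)c1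
F5 | step 11 | (1R,2S)-2-[5-allyl-2,4-bis(methoxymethoxy)phenyl]-1-(3,4,5-trimethoxyphenyl)propan-1-ol | C[C@@H](c1cc(CC=C)c(OCOC)cc1OCOC)[C@@H](O)c1cc(OC)c(OC)c(OC)c1
F6 | step 11 | 4-allyl-6-[(1R,2S)-1-hydroxy-1-(3,4,5-trimethoxyphenyl)propan-2-yl]benzene-1,3-diol | C[C@@H](c1cc(CC=C)c(O)cc1O)[C@@H](O)c1cc(OC)c(OC)c(OC)c1
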